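## Structural features

- Compound 28 is a germacranolide: a ten-membered carbocycle (C1–C10) fused trans at C6–C7 (6R,7S) to an α-methylene-γ-butyrolactone (ring O on C6, C11 on C7, C13 the exocyclic methylene, C12 the carbonyl).
- The carbocycle carries a ketone at C1, a secondary hydroxyl at C3 (3S), a methyl at C4 (4R), an angelate at C8 (8S) and, at C10, a quaternary centre with methyl C14 and an acetate (10R). C2, C5 and C9 are methylenes and no ring olefin is left.
- The stereocentres form a contiguous triad C6–C7–C8, an adjacent pair C3–C4 (hydroxyl and methyl cis on the ring) and the isolated quaternary C10 next to the ketone.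
- Fragile groups: the C1/C3 β-hydroxy ketone (dehydration, retro-aldol), the tertiary α-acetoxy ketone (α-ketol shift, acyl migration), the (Z)-angelate (isomerisation to tiglate) and the exo-methylene lactone (Michael acceptor; the lactone can also migrate to O8).
- The real difficulty is a saturated, conformationally mobile ten-membered ring with six stereocentres and no alkene to suggest a ring closure.
- Feature exploited: a C6 ketone with a (1(10)E)-alkene is a cyclodec-5-enone, the product pattern of an oxy-Cope ring expansion of the cyclohexane C1–C6. C8–C9 is the bond formed, C1–C6 the bond broken, and C3/C4 ride untouched on the six-membered ring.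
- Remark: every intermediate carries the locants (C1–C15) of the atoms it becomes in 28.

## Logic of the disconnections

**28 back to 25.** The O–Si bond at O3 and the acyl C–O bond at O8 are cut. The free β-hydroxy ketone and the isomerisable angelate are best unveiled last. This asks for two orthogonal ethers (silyl at O3, 4-methoxybenzyl at O8) and an esterification that does not isomerise the angelate.

**25 back to 22.** The C1=O and C10–O bonds are traced to the C1=C10 alkene (acetylation, alcohol oxidation, syn-dihydroxylation). The quaternary acetoxy ketone becomes one trisubstituted (E)-alkene. The forward demand is attack on one face of that alkene only, and chemoselectivity over the acrylate.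

**22 back to 19.** The C11=C13 bond is cut (α-methylenation of the lactone). The Michael acceptor is then absent from the reduction step; it has to be installed before the C1 ketone exists.

**19 back to 17.** The lactone C12–O6 bond and the C6–H bond are cut. The lactone becomes a 6-keto ester whose ketone is the oxy-Cope carbonyl. The reduction must give 6R, that is O6 trans to the C7 side chain and syn to O8.

**17 back to 15 (key).** C8–C9 and C7–C11 are cut and C1–C6 is reconnected. The ten-membered ring collapses to a cyclohexane with two alkenyl arms, and two stereocentres plus the alkene geometry vanish. The forward step must run through one chair transition state and must alkylate the nascent enolate before it relaxes.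

**15 back to 10 and 12.** The C6–C7 bond is cut (acetylide addition, then trans-reduction). The enol ether arm comes from a two-carbon alkoxyacetylide. Addition must occur anti to the ring substituents and the alkyne must be reduced to the (E)-enol ether.

**10 back to 8, and 8 back to 5.** In 10 the C1–H bond is "cut" (it is set by protonation of a dienolate), which makes the C1 configuration of 8 irrelevant. In 8 the C1–C6 bond is cut (oxidative carbonyl-ene cyclisation of the citronellol type). The ring becomes an open chain that holds only C3 and C4.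

**5 back to 2.** The C3–C4 bond is cut (anti-crotylation), followed by protection and terminal hydroboration. Both chain stereocentres come from one reagent-controlled step on an achiral aldehyde. Compound 2 comes from 1 by oxidation, and 12 from 11 by vinyl ether formation.

## Other disconnections considered

**Alternative 1:** the first that comes to mind. Cut C6–C7 and the lactone C–O bond, and close both rings by an intramolecular Barbier/Nozaki–Hiyama allylation of the aldehyde–allylic bromide A1 (CrCl2 or zinc), converging on 25.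
- A1 must already hold C3, C4, C8 and C10, so four stereocentres have to be built linearly on an open chain.
- Its α-acetoxy ketone is reducible by low-valent chromium, and its ketone competes with the aldehyde.
- The closure is an end-to-end ten-membered cyclisation under high dilution, with the C6/C7 relation left to an uncontrolled medium-ring transition state.
- The chosen plan makes the ring unimolecularly from a six-membered ring and fixes C7/C8 through a chair.

**Alternative 2:** cut C1=C10 and close the lactone-bearing diene A2 by ring-closing metathesis with a molybdenum or ruthenium alkylidene, converging on 22.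
- A trisubstituted alkene in a strained ten-membered ring is among the least favourable metathesis closures; dimerisation is likely.
- The (E)-geometry, on which the later face-selective oxidation depends, is not controlled.
- The acrylate is a competing metathesis partner.
- The oxy-Cope step gives the (E)-alkene as a consequence of its chair geometry.

**Alternative 3:** a bicyclic template. Cut C1–C6 in the sense of an oxidative cleavage: ozonolysis of the ring-fusion alkene of octalin A3 would give the ten-membered 1,6-diketone A4.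
- The template would set C3, C4, C7, C8 and C10 on a rigid decalin.
- However, A4 has two enolisable ketones placed for transannular aldol closure.
- C6 must then be reduced selectively in the presence of C1, with no handle for its configuration.
- A3, with five stereocentres on a tetrasubstituted octalin, is no easier to make than 15. The oxy-Cope delivers the two carbonyl-level positions already differentiated, as an enolate and an alkene.

Key step: step 10

## Steps

Step 1
Reactants: 1 4-methylpent-3-en-1-ol
Product: 2 4-methylpent-3-enal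
Conditions: Dess–Martin periodinane, pyridine, CH2Cl2, 0 °C; used crude
Reagents that add atoms: none
Why: Dess–Martin oxidation of a primary alcohol; the pyridine buffer keeps the β,γ-unsaturated aldehyde from moving into conjugation.

Step 2
Reactants: 2 4-methylpent-3-enal
Product: 3 (3R,4S)-3,7-dimethylocta-1,6-dien-4-ol
Conditions: (E)-but-2-ene, n-BuLi, KOt-Bu, THF, −45 °C; (+)-Ipc2BOMe, −78 °C; BF3·OEt2; 2, −78 °C; then NaOH, H2O2
Reagents that add atoms: (E)-but-2-ene, C/C=C/C, delivered as B-[(E)-but-2-enyl]bis(isopinocampheyl)borane, C/C=C/CB([C@H]1C[C@H]2C[C@@H]([C@@H]1C)C2(C)C)[C@H]1C[C@H]2C[C@@H]([C@@H]1C)C2(C)C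
Why: Brown crotylboration through a closed chair (Zimmerman–Traxler) transition state; the (E)-crotyl geometry gives the anti relation of methyl and hydroxyl (C4/C3 of the target), and the isopinocampheyl groups derived from (−)-α-pinene direct attack to the Re face of the aldehyde, which should give 3R,4S.

Step 3
Reactants: 3 (3R,4S)-3,7-dimethylocta-1,6-dien-4-ol
Product: 4 tert-butyl{[(3R,4S)-3,7-dimethylocta-1,6-dien-4-yl]oxy}dimethylsilane
Conditions: TBSCl, imidazole, DMF, 25 °C
Reagents that add atoms: tert-butyldimethylsilyl chloride, CC(C)(C)[Si](C)(C)Cl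
Why: Standard silylation of a secondary alcohol; the ether must survive chromium oxidation, strong bases and hydride reagents and is removed last.

Step 4
Reactants: 4 tert-butyl{[(3R,4S)-3,7-dimethylocta-1,6-dien-4-yl]oxy}dimethylsilane
Product: 5 (3R,4S)-4-[(tert-butyldimethylsilyl)oxy]-3,7-dimethyloct-6-en-1-ol
Conditions: 9-BBN, THF, 0 → 25 °C; then NaOH, H2O2
Reagents that add atoms: hydrogen peroxide, OO
Why: Anti-Markovnikov hydroboration–oxidation; 9-BBN discriminates strongly in favour of the monosubstituted alkene over the trisubstituted one.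

Step 5
Reactants: 5 (3R,4S)-4-[(tert-butyldimethylsilyl)oxy]-3,7-dimethyloct-6-en-1-ol
Product: 8 (4S,5R)-4-[(tert-butyldimethylsilyl)oxy]-5-methyl-2-(prop-1-en-2-yl)cyclohexan-1-one as a mixture of C2 epimers, via aldehyde 6 (not isolated), via cyclohexanol 7 (not isolated)
Conditions: pyridinium chlorochromate [C5H5NH][CrO3Cl] (3 equiv), CH2Cl2, 25 °C
Reagents that add atoms: none
Why: Oxidative cationic cyclisation as known for citronellol to isopulegone: the acidic chromium reagent oxidises the alcohol to aldehyde 6, promotes the intramolecular carbonyl-ene closure of the C1–C6 bond to 7 and oxidises 7 to the ketone. The C1 configuration (C2 of the cyclohexanone) is not controlled here and need not be, because step 6 erases it.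

Step 6
Reactants: 8 (4S,5R)-4-[(tert-butyldimethylsilyl)oxy]-5-methyl-2-(prop-1-en-2-yl)cyclohexan-1-one (epimer mixture)
Product: 10 (2S,4S,5R)-4-[(tert-butyldimethylsilyl)oxy]-5-methyl-2-(prop-1-en-2-yl)cyclohexan-1-one, via potassium dienolate 9 (not isolated)
Conditions: KN(SiMe3)2 (0.95 equiv), THF, −78 → 0 °C; then −78 °C, pivalic acid
Reagents that add atoms: none
Why: Both epimers of 8, and any conjugated isopropylidene isomer, give the same conjugated dienolate 9, so the step is stereoconvergent. Kinetic α-protonation (deconjugative protonation of a dienolate) by the bulky acid should come from the ring face opposite the C3 silyloxy group, because the chair-like axial approach on the other face is syn-axial to it; this leaves isopropenyl cis to both the silyloxy and the methyl group.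

Step 7
Reactants: 11 4-methoxybenzyl alcohol
Product: 12 1-({[(E)-1,2-dichloroethenyl]oxy}methyl)-4-methoxybenzene
Conditions: KH, THF, 0 °C; Cl2C=CHCl, 25 °C
Reagents that add atoms: trichloroethylene, ClC=C(Cl)Cl
Why: Known dichlorovinyl ether synthesis: the alkoxide adds to dichloroacetylene formed in situ from trichloroethylene, and trans-addition gives the (E)-1,2-dichlorovinyl ether, a stable precursor of the alkoxyacetylide.

Step 8
Reactants: 10 (2S,4S,5R)-4-[(tert-butyldimethylsilyl)oxy]-5-methyl-2-(prop-1-en-2-yl)cyclohexan-1-one; 12 1-({[(E)-1,2-dichloroethenyl]oxy}methyl)-4-methoxybenzene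
Product: 14 (1S,2S,4S,5R)-4-[(tert-butyldimethylsilyl)oxy]-1-{[(4-methoxybenzyl)oxy]ethynyl}-5-methyl-2-(prop-1-en-2-yl)cyclohexan-1-ol, via lithium acetylide 13 (not isolated)
Conditions: 12, n-BuLi (2 equiv), THF, −78 → −40 °C; CeCl3, −78 °C; then 10
Reagents that add atoms: none
Why: Elimination and lithium–chlorine exchange convert 12 into alkoxyacetylide 13; its trivalent cerium derivative adds to the enolisable ketone without epimerising C1. The three ring substituents of 10 lie on one face (in either chair the axial C4 methyl or the axial isopropenyl shields it), so the acetylide should enter anti to all of them, giving the alkynyl group trans to isopropenyl.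

Step 9
Reactants: 14 (1S,2S,4S,5R)-4-[(tert-butyldimethylsilyl)oxy]-1-{[(4-methoxybenzyl)oxy]ethynyl}-5-methyl-2-(prop-1-en-2-yl)cyclohexan-1-ol
Product: 15 (1S,2S,4S,5R)-4-[(tert-butyldimethylsilyl)oxy]-1-{(E)-2-[(4-methoxybenzyl)oxy]ethenyl}-5-methyl-2-(prop-1-en-2-yl)cyclohexan-1-ol
Conditions: LiAlH4, THF, 0 → 25 °C; aq. NaOH work-up, base-washed silica
Reagents that add atoms: none
Why: Alkoxide-directed trans-hydroalumination of a propargylic alcohol, the standard route to (E)-allylic alcohols and known for alkoxyethynyl carbinols, gives the (E)-enol ether. The acid-labile product is kept basic and used at once.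

Step 10
Reactants: 15 (1S,2S,4S,5R)-4-[(tert-butyldimethylsilyl)oxy]-1-{(E)-2-[(4-methoxybenzyl)oxy]ethenyl}-5-methyl-2-(prop-1-en-2-yl)cyclohexan-1-ol
Product: 17 ethyl [(3S,4R,7R,8S,1(10)E)-3-[(tert-butyldimethylsilyl)oxy]-8-[(4-methoxybenzyl)oxy]-4,10-dimethyl-6-oxocyclodec-1(10)-en-7-yl]acetate (target locants), via potassium enolate 16 (not isolated)
Conditions: KN(SiMe3)2, 18-crown-6, THF, −78 → 0 °C; then −78 °C, BrCH2CO2Et; AcOH quench at −78 °C
Reagents that add atoms: ethyl bromoacetate, BrCC(=O)OCC
Why: The dissociated potassium alkoxide of 15 undergoes a [3,3]-sigmatropic shift in which C8–C9 forms and C1–C6 breaks, giving the ten-membered enolate 16, which is alkylated at C7 in the same flask. The closest known reaction type is the anionic oxy-Cope ring expansion of trans-1,2-dialkenylcyclohexanols to (E)-cyclodec-5-enones with in situ enolate alkylation. The ten-membered ring is not closed end to end but arises by four-atom ring expansion of the six-membered ring, so no high dilution or medium-ring closure is involved. The trans-diequatorial alkenyl groups enforce a chair transition state shaped like a trans-decalin; the ring bonds C1–C2 and C6–C5 are equatorial in it, which gives the (E)-C1=C10 alkene and an enolate with C5 trans to C8. C8 is set by chirality transfer from C1/C6: the (E)-enol ether places the benzyloxy group equatorial in this chair, which corresponds to 8S. C7 is set by alkylation on the peripheral face of the nascent enolate, whose inner face is covered by the transannular C1=C10 unit, which places the acetate arm trans to O8. The step needs chair over boat (secured by the trans-1,2 arrangement, at the price of an axial C4 methyl that is syn-axial only to the oxyanion), C- over O-alkylation (soft bromide, free enolate) and no β-elimination of the benzyloxide (the C8–O bond lies near the nodal plane of the enolate and the enolate is trapped cold). The regiodefined C6 enolate and the C1=C10 alkene are the two handles from which the lactone and the acetoxy ketone are later made.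

Step 11
Reactants: 17 ethyl [(3S,4R,7R,8S,1(10)E)-3-[(tert-butyldimethylsilyl)oxy]-8-[(4-methoxybenzyl)oxy]-4,10-dimethyl-6-oxocyclodec-1(10)-en-7-yl]acetate
Product: 19 (3S,4R,6R,7R,8S,1(10)E)-3-[(tert-butyldimethylsilyl)oxy]-8-[(4-methoxybenzyl)oxy]germacr-1(10)-en-12,6-olide (trans-fused butanolide), via hydroxy ester 18 (not isolated)
Conditions: Zn(BH4)2, Et2O, −30 → 0 °C; then PPTS, toluene, 60 °C
Reagents that add atoms: none
Why: Chelation-controlled reduction of a β-alkoxy ketone: zinc bridges the C6 carbonyl and the C8 benzyloxy oxygen, and hydride is delivered anti to the axial C7 substituent of the chelate, which should give the 6,8-syn and 6,7-trans alcohol (6R). The γ-hydroxy ester then closes to the trans-fused lactone under mild acid.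

Step 12
Reactants: 19 (3S,4R,6R,7R,8S,1(10)E)-3-[(tert-butyldimethylsilyl)oxy]-8-[(4-methoxybenzyl)oxy]germacr-1(10)-en-12,6-olide
Product: 22 (3S,4R,6R,7R,8S,1(10)E)-3-[(tert-butyldimethylsilyl)oxy]-8-[(4-methoxybenzyl)oxy]germacra-1(10),11(13)-dien-12,6-olide, via Mannich base 20 (not isolated), via ammonium iodide 21 (not isolated)
Conditions: LiN(SiMe3)2, THF, −78 °C; CH2=NMe2+ I−, −78 → 0 °C; then MeI, MeOH, 25 °C; aq. NaHCO3
Reagents that add atoms: Eschenmoser's salt, C=[N+](C)C.[I-]
Why: Standard α-methylenation of a γ-lactone: Mannich reaction of the lactone enolate, quaternisation and base-induced elimination. It is done now because no ketone, acetate or angelate is yet present to compete for the base.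

Step 13
Reactants: 22 (3S,4R,6R,7R,8S,1(10)E)-3-[(tert-butyldimethylsilyl)oxy]-8-[(4-methoxybenzyl)oxy]germacra-1(10),11(13)-dien-12,6-olide
Product: 23 (1R,3S,4R,6R,7R,8S,10R)-3-[(tert-butyldimethylsilyl)oxy]-1,10-dihydroxy-8-[(4-methoxybenzyl)oxy]germacr-11(13)-en-12,6-olide
Conditions: OsO4 (cat.), N-methylmorpholine N-oxide, acetone/H2O, 0 °C
Reagents that add atoms: N-methylmorpholine N-oxide, C[N+]1([O-])CCOCC1; water, O; the oxygen is passed on by catalytic osmium tetroxide, O=[Os](=O)(=O)=O
Why: Syn-dihydroxylation; the strained, electron-rich (E)-trisubstituted alkene should react well before the electron-poor acrylate. Only the peripheral face of the (E)-alkene is open, and in the conformer imposed by the trans-lactone (C14 pointing to the same side as H6) this is the face that gives 10R, the same sense in which 1(10)-oxidised trans-6,12-germacranolides arise.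

Step 14
Reactants: 23 (1R,3S,4R,6R,7R,8S,10R)-3-[(tert-butyldimethylsilyl)oxy]-1,10-dihydroxy-8-[(4-methoxybenzyl)oxy]germacr-11(13)-en-12,6-olide
Product: 24 (3S,4R,6R,7R,8S,10R)-3-[(tert-butyldimethylsilyl)oxy]-10-hydroxy-8-[(4-methoxybenzyl)oxy]-1-oxogermacr-11(13)-en-12,6-olide
Conditions: IBX, DMSO, 25 °C
Reagents that add atoms: none
Why: IBX oxidises the secondary hydroxyl of a secondary/tertiary 1,2-diol to the α-hydroxy ketone without glycol cleavage; the tertiary C10 hydroxyl cannot be oxidised.

Step 15
Reactants: 24 (3S,4R,6R,7R,8S,10R)-3-[(tert-butyldimethylsilyl)oxy]-10-hydroxy-8-[(4-methoxybenzyl)oxy]-1-oxogermacr-11(13)-en-12,6-olide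
Product: 25 (3S,4R,6R,7R,8S,10R)-10-acetoxy-3-[(tert-butyldimethylsilyl)oxy]-8-[(4-methoxybenzyl)oxy]-1-oxogermacr-11(13)-en-12,6-olide
Conditions: Ac2O, DMAP, Et3N, CH2Cl2, 25 → 40 °C
Reagents that add atoms: acetic anhydride, CC(=O)OC(C)=O
Why: DMAP-catalysed (Steglich-type) acetylation of a tertiary alcohol; it is done before the angelate is present so that the forcing conditions cannot isomerise it.

Step 16
Reactants: 25 (3S,4R,6R,7R,8S,10R)-10-acetoxy-3-[(tert-butyldimethylsilyl)oxy]-8-[(4-methoxybenzyl)oxy]-1-oxogermacr-11(13)-en-12,6-olide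
Product: 26 (3S,4R,6R,7R,8S,10R)-10-acetoxy-3-[(tert-butyldimethylsilyl)oxy]-8-hydroxy-1-oxogermacr-11(13)-en-12,6-olide
Conditions: DDQ, CH2Cl2/pH 7 phosphate buffer, 0 → 25 °C
Reagents that add atoms: none
Why: Oxidative cleavage of the 4-methoxybenzyl ether under neutral conditions, which leaves the silyl ether, the acetate, the ketone and the acrylate untouched.

Step 17
Reactants: 26 (3S,4R,6R,7R,8S,10R)-10-acetoxy-3-[(tert-butyldimethylsilyl)oxy]-8-hydroxy-1-oxogermacr-11(13)-en-12,6-olide
Product: 27 (3S,4R,6R,7S,8S,10R)-10-acetoxy-8-(angeloyloxy)-3-[(tert-butyldimethylsilyl)oxy]-1-oxogermacr-11(13)-en-12,6-olide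
Conditions: angelic acid, 2,4,6-Cl3C6H2COCl, Et3N, toluene, 25 °C; then 26, toluene, 80 °C
Reagents that add atoms: angelic acid, C/C=C(/C)C(=O)O
Why: Yamaguchi-type esterification through the preformed mixed anhydride without a nucleophilic catalyst, the conditions known to acylate hindered secondary alcohols with retention of the (Z)-geometry.

Step 18
Reactants: 27 (3S,4R,6R,7S,8S,10R)-10-acetoxy-8-(angeloyloxy)-3-[(tert-butyldimethylsilyl)oxy]-1-oxogermacr-11(13)-en-12,6-olide
Product: 28 (3S,4R,6R,7S,8S,10R)-10-acetoxy-8-(angeloyloxy)-3-hydroxy-1-oxogermacr-11(13)-en-12,6-olide (CNP0141210.6)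
Conditions: HF·pyridine, pyridine, THF, 0 → 25 °C
Reagents that add atoms: none
Why: Buffered acidic fluoride removes the secondary silyl ether without the base that would dehydrate the β-hydroxy ketone or move the acyl groups.

## Compound list

1 | 4-methylpent-3-en-1-ol | CC(C)=CCCO | starting material
2 | 4-methylpent-3-enal | CC(C)=CCC=O | intermediate
3 | (3R,4S)-3,7-dimethylocta-1,6-dien-4-ol | C=C[C@@H](C)[C@@H](O)CC=C(C)C | intermediate
4 | tert-butyl{[(3R,4S)-3,7-dimethylocta-1,6-dien-4-yl]oxy}dimethylsilane | C=C[C@@H](C)[C@@H](O[Si](C)(C)C(C)(C)C)CC=C(C)C | intermediate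
5 | (3R,4S)-4-[(tert-butyldimethylsilyl)oxy]-3,7-dimethyloct-6-en-1-ol | OCC[C@@H](C)[C@@H](O[Si](C)(C)C(C)(C)C)CC=C(C)C | intermediate
6 | (3R,4S)-4-[(tert-butyldimethylsilyl)oxy]-3,7-dimethyloct-6-enal | O=CC[C@@H](C)[C@@H](O[Si](C)(C)C(C)(C)C)CC=C(C)C | intermediate (not isolated)
7 | (4S,5R)-4-[(tert-butyldimethylsilyl)oxy]-5-methyl-2-(prop-1-en-2-yl)cyclohexan-1-ol, C1/C2 mixture | OC1C[C@@H](C)[C@@H](O[Si](C)(C)C(C)(C)C)CC1C(C)=C | intermediate (not isolated)
8 | (4S,5R)-4-[(tert-butyldimethylsilyl)oxy]-5-methyl-2-(prop-1-en-2-yl)cyclohexan-1-one, C2 epimers | O=C1C[C@@H](C)[C@@H](O[Si](C)(C)C(C)(C)C)CC1C(C)=C | intermediate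
9 | potassium (4S,5R)-4-[(tert-butyldimethylsilyl)oxy]-5-methyl-2-(prop-1-en-2-yl)cyclohex-1-en-1-olate | [K+].[O-]C1=C(C(C)=C)C[C@H](O[Si](C)(C)C(C)(C)C)[C@H](C)C1 | intermediate (not isolated)
10 | (2S,4S,5R)-4-[(tert-butyldimethylsilyl)oxy]-5-methyl-2-(prop-1-en-2-yl)cyclohexan-1-one | O=C1C[C@@H](C)[C@@H](O[Si](C)(C)C(C)(C)C)C[C@H]1C(C)=C | intermediate
11 | 4-methoxybenzyl alcohol | COc1ccc(CO)cc1 | starting material
12 | 1-({[(E)-1,2-dichloroethenyl]oxy}methyl)-4-methoxybenzene | COc1ccc(CO/C(Cl)=C\Cl)cc1 | intermediate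
13 | lithium 2-[(4-methoxybenzyl)oxy]ethynide | [Li+].[C-]#COCc1ccc(OC)cc1 | intermediate (not isolated)
14 | (1S,2S,4S,5R)-4-[(tert-butyldimethylsilyl)oxy]-1-{[(4-methoxybenzyl)oxy]ethynyl}-5-methyl-2-(prop-1-en-2-yl)cyclohexan-1-ol | O[C@@]1(C#COCc2ccc(OC)cc2)C[C@@H](C)[C@@H](O[Si](C)(C)C(C)(C)C)C[C@H]1C(C)=C | intermediate
15 | (1S,2S,4S,5R)-4-[(tert-butyldimethylsilyl)oxy]-1-{(E)-2-[(4-methoxybenzyl)oxy]ethenyl}-5-methyl-2-(prop-1-en-2-yl)cyclohexan-1-ol | O[C@@]1(/C=C/OCc2ccc(OC)cc2)C[C@@H](C)[C@@H](O[Si](C)(C)C(C)(C)C)C[C@H]1C(C)=C | intermediate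
16 | potassium enolate of the ten-membered ketone (C6=C7 enolate, C5 trans to C8; 1(10)E) | [K+].[O-]/C1=C\[C@@H](OCc2ccc(OC)cc2)C/C(C)=C/C[C@H](O[Si](C)(C)C(C)(C)C)[C@H](C)C1 | intermediate (not isolated)
17 | ethyl [(3S,4R,7R,8S,1(10)E)-3-[(tert-butyldimethylsilyl)oxy]-8-[(4-methoxybenzyl)oxy]-4,10-dimethyl-6-oxocyclodec-1(10)-en-7-yl]acetate | O=C1C[C@@H](C)[C@@H](O[Si](C)(C)C(C)(C)C)C/C=C(C)/C[C@H](OCc2ccc(OC)cc2)[C@H]1CC(=O)OCC | intermediate
18 | ethyl [(3S,4R,6R,7S,8S,1(10)E)-3-[(tert-butyldimethylsilyl)oxy]-6-hydroxy-8-[(4-methoxybenzyl)oxy]-4,10-dimethylcyclodec-1(10)-en-7-yl]acetate | O[C@@H]1C[C@@H](C)[C@@H](O[Si](C)(C)C(C)(C)C)C/C=C(C)/C[C@H](OCc2ccc(OC)cc2)[C@H]1CC(=O)OCC | intermediate (not isolated)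
19 | (3S,4R,6R,7R,8S,1(10)E)-3-[(tert-butyldimethylsilyl)oxy]-8-[(4-methoxybenzyl)oxy]germacr-1(10)-en-12,6-olide | C1C(=O)O[C@@H]2C[C@@H](C)[C@@H](O[Si](C)(C)C(C)(C)C)C/C=C(C)/C[C@H](OCc3ccc(OC)cc3)[C@@H]12 | intermediate
20 | 13-(dimethylamino) derivative of 19 (C11 epimers) | CN(C)CC1C(=O)O[C@@H]2C[C@@H](C)[C@@H](O[Si](C)(C)C(C)(C)C)C/C=C(C)/C[C@H](OCc3ccc(OC)cc3)[C@@H]12 | intermediate (not isolated)
21 | 13-(trimethylammonio) derivative of 19, iodide | [I-].C[N+](C)(C)CC1C(=O)O[C@@H]2C[C@@H](C)[C@@H](O[Si](C)(C)C(C)(C)C)C/C=C(C)/C[C@H](OCc3ccc(OC)cc3)[C@@H]12 | intermediate (not isolated)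
22 | (3S,4R,6R,7R,8S,1(10)E)-3-[(tert-butyldimethylsilyl)oxy]-8-[(4-methoxybenzyl)oxy]germacra-1(10),11(13)-dien-12,6-olide | C=C1C(=O)O[C@@H]2C[C@@H](C)[C@@H](O[Si](C)(C)C(C)(C)C)C/C=C(C)/C[C@H](OCc3ccc(OC)cc3)[C@@H]12 | intermediate
23 | (1R,3S,4R,6R,7R,8S,10R)-3-[(tert-butyldimethylsilyl)oxy]-1,10-dihydroxy-8-[(4-methoxybenzyl)oxy]germacr-11(13)-en-12,6-olide | C=C1C(=O)O[C@@H]2C[C@@H](C)[C@@H](O[Si](C)(C)C(C)(C)C)C[C@@H](O)[C@](C)(O)C[C@H](OCc3ccc(OC)cc3)[C@@H]12 | intermediate
24 | (3S,4R,6R,7R,8S,10R)-3-[(tert-butyldimethylsilyl)oxy]-10-hydroxy-8-[(4-methoxybenzyl)oxy]-1-oxogermacr-11(13)-en-12,6-olide | C=C1C(=O)O[C@@H]2C[C@@H](C)[C@@H](O[Si](C)(C)C(C)(C)C)CC(=O)[C@](C)(O)C[C@H](OCc3ccc(OC)cc3)[C@@H]12 | intermediate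
25 | (3S,4R,6R,7R,8S,10R)-10-acetoxy-3-[(tert-butyldimethylsilyl)oxy]-8-[(4-methoxybenzyl)oxy]-1-oxogermacr-11(13)-en-12,6-olide | C=C1C(=O)O[C@@H]2C[C@@H](C)[C@@H](O[Si](C)(C)C(C)(C)C)CC(=O)[C@](C)(OC(C)=O)C[C@H](OCc3ccc(OC)cc3)[C@@H]12 | intermediate
26 | (3S,4R,6R,7R,8S,10R)-10-acetoxy-3-[(tert-butyldimethylsilyl)oxy]-8-hydroxy-1-oxogermacr-11(13)-en-12,6-olide | C=C1C(=O)O[C@@H]2C[C@@H](C)[C@@H](O[Si](C)(C)C(C)(C)C)CC(=O)[C@](C)(OC(C)=O)C[C@H](O)[C@@H]12 | intermediate
27 | (3S,4R,6R,7S,8S,10R)-10-acetoxy-8-(angeloyloxy)-3-[(tert-butyldimethylsilyl)oxy]-1-oxogermacr-11(13)-en-12,6-olide | C=C1C(=O)O[C@@H]2C[C@@H](C)[C@@H](O[Si](C)(C)C(C)(C)C)CC(=O)[C@](C)(OC(C)=O)C[C@H](OC(=O)/C(C)=C\C)[C@@H]12 | intermediate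
28 | (3S,4R,6R,7S,8S,10R)-10-acetoxy-8-(angeloyloxy)-3-hydroxy-1-oxogermacr-11(13)-en-12,6-olide | C=C1C(=O)O[C@@H]2C[C@@H](C)[C@@H](O)CC(=O)[C@](C)(OC(C)=O)C[C@H](OC(=O)/C(C)=C\C)[C@@H]12 | target

## Step count and least certain steps

Total: 18 steps. Longest linear sequence: 17 steps (steps 1–6 and 8–18, from 1); step 7 prepares 12 from 11.

**Step 10 (key step).**
- What may go wrong: leakage through a boat or a dissociative (retro-addition/recombination) pathway would erode the C8 configuration; loss of the benzyloxide from the β-alkoxy enolate; O-alkylation; or alkylation after the enolate has relaxed to another conformer, with loss of C7 control.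
- Fallback: carry out the rearrangement under neutral conditions and separate it from the alkylation. Compound 15 is silylated (TMSCl, imidazole) to the trimethylsilyl ether F1. Thermal siloxy-Cope rearrangement of F1 (sealed tube, about 200 °C, base-washed glass) should give the ten-membered silyl enol ether F2 without any free enolate. The lithium enolate is then released with MeLi at −78 °C and alkylated with ethyl bromoacetate, returning to the route at 17. In this variant the C7 configuration is set by the preferred conformer of the lithium enolate and by the neighbouring C8 ether, not by the nascent geometry.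

**Step 6.**
- What may go wrong: poor facial selectivity in the protonation, or γ-protonation to the conjugated ketone.
- Fallback: do not correct C1 at all. The more stable epimer, (2R,4S,5R) ketone F3, is taken from 8 and given the geometrically complementary partner. Cerium acetylide addition as in step 8 should give the propargylic alcohol F4. Semihydrogenation over Pd/CaCO3 poisoned with Pb(OAc)2 and quinoline gives the (Z)-enol ether F5, in which the benzyloxy group is axial in the chair and the same 8S centre results. After the anionic oxy-Cope step the enolate is trapped with TMSCl as F2 (the compound of the step 10 fallback) and then alkylated through its lithium enolate, returning at 17.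

**Step 11.**
- What may go wrong: hydride delivery to the other carbonyl face if the ring cannot adopt the zinc chelate; the 6S alcohol would close to the cis-lactone.
- Fallback: invert C6 during lactonisation. The cis-lactone F6 is opened with Me2AlNMe2 (from Me3Al and Me2NH·HCl) to the hydroxy dimethylamide F7, which cannot relactonise easily. Mesylation gives F8. On warming in aqueous THF the amide oxygen displaces the mesylate with inversion, and hydrolysis of the iminium lactone returns the trans-lactone 19.

**Step 13.**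
- What may go wrong: competing osmylation of the exo-methylene lactone, or incomplete face selectivity at the ring alkene.
- Fallback: change the order so that no acrylate is present. Lactone 19 is dihydroxylated to diol F9 and protected as acetonide F10 (2,2-dimethoxypropane, PPTS). The lactone is methylenated as in step 12 to give F11, and aqueous acetic acid releases 23. The face selectivity can be re-examined on 19, whose ring has one sp2 centre fewer.

**Step 15.**
- What may go wrong: sluggish acylation of the hindered tertiary α-ketol; under forcing conditions, α-ketol rearrangement or β-elimination of the C3 silyloxy group.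
- Fallback: place the acetate before the ketone exists, by intramolecular delivery. Diol 23 is converted with MeC(OMe)3 and PPTS into the cyclic orthoacetate F12. Mild aqueous acid opens it; the ester is expected to end up on the more hindered (tertiary) oxygen, giving hydroxy acetate F13. This is oxidised at once with IBX, before acyl migration, to return at 25.

## Further compounds

F1 | step 10 | trimethylsilyl ether of 15 | C[Si](C)(C)O[C@@]1(/C=C/OCc2ccc(OC)cc2)C[C@@H](C)[C@@H](O[Si](C)(C)C(C)(C)C)C[C@H]1C(C)=C
F2 | step 10 | ten-membered C6 trimethylsilyl enol ether (3S,4R,8S; 1(10)E; C5 trans to C8) | C[Si](C)(C)O/C1=C\[C@@H](OCc2ccc(OC)cc2)C/C(C)=C/C[C@H](O[Si](C)(C)C(C)(C)C)[C@H](C)C1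
F3 | step 6 | (2R,4S,5R)-4-[(tert-butyldimethylsilyl)oxy]-5-methyl-2-(prop-1-en-2-yl)cyclohexan-1-one | O=C1C[C@@H](C)[C@@H](O[Si](C)(C)C(C)(C)C)C[C@@H]1C(C)=C
F4 | step 6 | (1R,2R,4S,5R)-4-[(tert-butyldimethylsilyl)oxy]-1-{[(4-methoxybenzyl)oxy]ethynyl}-5-methyl-2-(prop-1-en-2-yl)cyclohexan-1-ol | O[C@]1(C#COCc2ccc(OC)cc2)C[C@@H](C)[C@@H](O[Si](C)(C)C(C)(C)C)C[C@@H]1C(C)=C
F5 | step 6 | (1R,2R,4S,5R)-4-[(tert-butyldimethylsilyl)oxy]-1-{(Z)-2-[(4-methoxybenzyl)oxy]ethenyl}-5-methyl-2-(prop-1-en-2-yl)cyclohexan-1-ol | O[C@]1(/C=C\OCc2ccc(OC)cc2)C[C@@H](C)[C@@H](O[Si](C)(C)C(C)(C)C)C[C@@H]1C(C)=C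
F6 | step 11 | C6 epimer of 19 (cis-fused lactone) | C1C(=O)O[C@H]2C[C@@H](C)[C@@H](O[Si](C)(C)C(C)(C)C)C/C=C(C)/C[C@H](OCc3ccc(OC)cc3)[C@@H]12
F7 | step 11 | N,N-dimethylamide of the 6-epi hydroxy acid | O[C@H]1C[C@@H](C)[C@@H](O[Si](C)(C)C(C)(C)C)C/C=C(C)/C[C@H](OCc2ccc(OC)cc2)[C@H]1CC(=O)N(C)C
F8 | step 11 | C6 mesylate of F7 | CS(=O)(=O)O[C@H]1C[C@@H](C)[C@@H](O[Si](C)(C)C(C)(C)C)C/C=C(C)/C[C@H](OCc2ccc(OC)cc2)[C@H]1CC(=O)N(C)C
F9 | step 13 | 1,10-diol of 19 | C1C(=O)O[C@@H]2C[C@@H](C)[C@@H](O[Si](C)(C)C(C)(C)C)C[C@@H](O)[C@](C)(O)C[C@H](OCc3ccc(OC)cc3)[C@@H]12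
F10 | step 13 | 1,10-acetonide of F9 | C1C(=O)O[C@@H]2C[C@@H](C)[C@@H](O[Si](C)(C)C(C)(C)C)C[C@H]3OC(C)(C)O[C@]3(C)C[C@H](OCc4ccc(OC)cc4)[C@@H]12
F11 | step 13 | 11(13)-methylene derivative of F10 | C=C1C(=O)O[C@@H]2C[C@@H](C)[C@@H](O[Si](C)(C)C(C)(C)C)C[C@H]3OC(C)(C)O[C@]3(C)C[C@H](OCc4ccc(OC)cc4)[C@@H]12
F12 | step 15 | cyclic 1,10-(methyl orthoacetate) of 23 | C=C1C(=O)O[C@@H]2C[C@@H](C)[C@@H](O[Si](C)(C)C(C)(C)C)C[C@H]3OC(C)(OC)O[C@]3(C)C[C@H](OCc4ccc(OC)cc4)[C@@H]12
F13 | step 15 | 10-O-acetyl derivative of 23 (C1 hydroxyl free) | C=C1C(=O)O[C@@H]2C[C@@H](C)[C@@H](O[Si](C)(C)C(C)(C)C)C[C@@H](O)[C@](C)(OC(C)=O)C[C@H](OCc3ccc(OC)cc3)[C@@H]12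
A1 | alternative 1 | seco aldehyde–allylic bromide for Barbier/Nozaki–Hiyama closure | O=CC[C@@H](C)[C@@H](O[Si](C)(C)C(C)(C)C)CC(=O)[C@](C)(OC(C)=O)C[C@H](OCc1ccc(OC)cc1)/C=C(\CBr)C(=O)OC
A2 | alternative 2 | lactone-bearing diene for ring-closing metathesis at C1=C10 | C=C1C(=O)O[C@H](C[C@@H](C)[C@@H](O[Si](C)(C)C(C)(C)C)CC=C)[C@H]1[C@@H](OCc1ccc(OC)cc1)CC(C)=C
A3 | alternative 3 | octalin template with C1=C6 ring-fusion alkene | C[C@@H]1CC2=C(C[C@@H]1O[Si](C)(C)C(C)(C)C)[C@](C)(OC(C)=O)C[C@H](OCc1ccc(OC)cc1)[C@H]2CC(=O)OC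
A4 | alternative 3 | ten-membered 1,6-diketone from ozonolysis of A3 | O=C1C[C@@H](C)[C@@H](O[Si](C)(C)C(C)(C)C)CC(=O)[C@](C)(OC(C)=O)C[C@H](OCc2ccc(OC)cc2)[C@H]1CC(=O)OC
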